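Hydroazulene numbering is used (C1 carbinol, C3 isopropenyl-bearing, C3a/C8a ring fusion, C5 the quaternary C–O carbon). Ring B (C3a–C4–C5–C6–C7–C8–C8a) is cut at both bonds of C5, its only oxygenated carbon, which becomes carbon monoxide. In one operation thexylborane ties the exocyclic methylene carbon (C4) and the allyl terminus (C6) of a monocyclic 2-allyl-2-methyl-3-methylenecyclopentane into a borepane; two boron-to-carbon shifts onto CO forge C4–C5 and C5–C6, closing ring B as the C5 ketone, while tethered hydride delivery sets the trans C3a/C8a fusion. Norflavesone, the C5 methyl, the isopropenyl group and the C1 carbinol follow.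

Key step: step 4

Remark 1: C9 is the pyran CH2; β is the face of the C8a methyl and α the opposite face; ring A is the cyclopentane, ring C the pyran, ring D the trione ring.
Remark 2: 1 and 8 are taken as catalogue compounds; the enolised triones 9–17 are drawn in one tautomer; ThxBH2 is (2,3-dimethylbutan-2-yl)borane, added as a preformed THF solution.
Remark 3: step 1 is a whole-cell reduction that adds hydrogen only.

Step 1
Reactants: 1 2-allyl-2-methylcyclopentane-1,3-dione
Product: 2 (2S,3S)-2-allyl-3-hydroxy-2-methylcyclopentan-1-one
Conditions: baker's yeast (Saccharomyces cerevisiae), sucrose, H2O, 30 °C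
Reagents that add atoms: none
Why: Enantiotopic-group-selective microbial ketone reduction (desymmetrisation of a prochiral 2,2-disubstituted cyclopentane-1,3-dione, long established for this very substrate): the yeast reductase delivers hydride to one carbonyl from the face of the smaller methyl group, which should make the quaternary carbon (future C8a) S and the carbinol carbon S (OH cis to allyl), the latter being re-set in steps 9 and 12.

Step 2
Reactants: 2 (2S,3S)-2-allyl-3-hydroxy-2-methylcyclopentan-1-one
Product: 3 (2S,3S)-2-allyl-2-methyl-3-(triethylsilyloxy)cyclopentan-1-one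
Conditions: Et3SiCl, imidazole, DMF, 0 °C
Reagents that add atoms: chlorotriethylsilane, CC[Si](Cl)(CC)CC
Why: Standard silylation of a secondary alcohol, which keeps the oxygen away from the borane of step 4 and is shed by the acid of step 8; no stereocentre is touched.

Step 3
Reactants: 3 (2S,3S)-2-allyl-2-methyl-3-(triethylsilyloxy)cyclopentan-1-one
Product: 4 (1S,2R)-2-allyl-2-methyl-3-methylidenecyclopentyl triethylsilyl ether
Conditions: Ph3PCH3Br, KOt-Bu, toluene, 90 °C
Reagents that add atoms: methyltriphenylphosphonium bromide, C[P+](c1ccccc1)(c1ccccc1)c1ccccc1.[Br-]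
Why: Wittig methylenation of a hindered ketone whose only α-stereocentre is quaternary and cannot epimerise; the new CH2 carbon becomes C4.

Step 4
Reactants: 4 (1S,2R)-2-allyl-2-methyl-3-methylidenecyclopentyl triethylsilyl ether
Product: 6 trans-fused 8a-methyl-1-(triethylsilyloxy)octahydroazulen-5(1H)-one, via thexylborepane 5 (not isolated)
Conditions: ThxBH2 (1.05 equiv), THF (high dilution), −20 to 23 °C; then CO (70 bar), H2O, 50 °C; then NaOAc, H2O2, H2O, 40 °C
Reagents that add atoms: carbon monoxide, [C-]#[O+]
Why: Cyclic hydroboration–carbonylation, the thexylborane annulation that turns 1,5-dienes into cycloheptanones and tethered dienes into trans-fused bicyclic ketones, is applied to 4. ThxBH2 should add first to the unhindered allyl group (boron on the terminal carbon, future C6), and the resulting Thx(R)B–H then adds across the exocyclic double bond through a seven-membered, four-centre transition state (boron on the CH2 carbon, future C4; hydrogen on C3a) to give borepane 5. Under CO the two ring B–C bonds migrate in turn from boron to the carbonyl carbon (thexyl is a poor migrating group and water drives the second shift), which forms C4–C5 and C5–C6 and so closes the seven-membered carbocycle by two 1,2-shifts onto one carbon; buffered peroxide then frees ketone 6. The single new stereocentre, C3a, is set by the tether: the B–H unit hangs from the α-oriented side chain on the quaternary carbon and reaches only the α-face of the neighbouring alkene, so hydrogen enters C3a from that face and C4 ends up trans to C8 (H-3a anti to the angular methyl). The step needs boron at the terminal carbon of both alkenes, which the bulk of the borane and the 1,1-disubstitution of the exocyclic alkene secure, and an intramolecular second hydroboration, which high dilution secures, while the silyl ether keeps the oxygen out of reach of the borane.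

Step 5
Reactants: 6 trans-fused 8a-methyl-1-(triethylsilyloxy)octahydroazulen-5(1H)-one
Product: 7 6-[(dimethylamino)methyl] derivative of 6 (Mannich base, both C6 epimers)
Conditions: LiN(i-Pr)2, THF, −78 °C; then CH2=NMe2 I (Eschenmoser's salt), −78 to 0 °C
Reagents that add atoms: N,N-dimethylmethyleneiminium iodide, C=[N+](C)C.[I-]
Why: Kinetic deprotonation followed by Mannich aminomethylation: the amide base should take a proton from C6, whose neighbour C7 is a plain methylene, in preference to C4, which is shielded by the ring-fusion carbon C3a and the adjacent quaternary C8a; the new C6 centre is erased in step 7 and needs no control.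

Step 6
Reactants: 8 2-isobutyrylphloroglucinol
Product: 9 norflavesone (2-isobutyryl-4,4-dimethylcyclohexane-1,3,5-trione, enol form)
Conditions: NaOMe, MeI (2.1 equiv), MeOH, 0 to 23 °C
Reagents that add atoms: iodomethane, CI
Why: Dearomative double C-methylation of an acylphloroglucinol (the second methyl enters the same, already methylated ring carbon), which should give the gem-dimethyl enolised trione; no stereocentre is formed.

Step 7
Reactants: 7 Mannich base; 9 norflavesone
Product: 10 tetracyclic hemiketal (5-hydroxy, both C5 epimers; H-6 α)
Conditions: toluene, 100 °C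
Reagents that add atoms: none
Why: Thermal Mannich-base alkylation of a cyclic 1,3-dione: the ammonium salt of 7 and the acidic trione loses Me2NH (E1cB) to an α-methylene ketone, which takes up the nucleophilic ring carbon of 9 in a Michael addition and closes to the hemiketal through the ring D oxygen next to the gem-dimethyl carbon; C6, α to the masked ketone, equilibrates to the epimer with the C9 branch equatorial on the chair of ring B (H-6 α).

Step 8
Reactants: 10 tetracyclic hemiketal
Product: 12 tetracyclic pyran with 1α-OH and 5β-methyl, via tertiary carbinol 11 (not isolated)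
Conditions: MeMgBr (excess), THF, −40 to 0 °C; then TsOH·H2O, MeOH/CH2Cl2, 23 °C
Reagents that add atoms: methylmagnesium bromide, C[Mg]Br
Why: Grignard addition followed by SN1 cycloetherification: the hemiketal alkoxide opens to the C5 ketone, which takes up methyl (either face), and acid then ionises the tertiary carbinol so that the ring D oxygen next to the gem-dimethyl carbon (the other flanking oxygen stays in the hydrogen-bonded chelate with the isobutyryl group) captures the C5 cation from the α-face through a chair-like arrangement with the C9 tether equatorial, which should give the trans-fused pyran with axial 5β-methyl, reversible ionisation funnelling any cis-fused ether to this more stable isomer; the same acid in methanol cleaves the silyl ether.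

Step 9
Reactants: 12 tetracyclic pyran with 1α-OH and 5β-methyl
Product: 13 the corresponding 1-ketone
Conditions: (n-Pr4N)RuO4 (5 mol %), N-methylmorpholine N-oxide, 4 Å molecular sieves, CH2Cl2, 23 °C
Reagents that add atoms: none
Why: Ley–Griffith oxidation of the hindered secondary alcohol, which removes the C1 configuration left over from step 1; the enolised trione carries no oxidisable C–H.

Step 10
Reactants: 13 1-ketone
Product: 15 2-en-1-one, via silyl enol ether 14 (not isolated)
Conditions: LiN(SiMe3)2, Me3SiCl, THF, −78 °C; then Pd(OAc)2, MeCN, 23 °C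
Reagents that add atoms: none
Why: Saegusa–Ito dehydrogenation: the C1 ketone can enolise only towards C2 because C8a is quaternary, so silylation and palladium-mediated β-hydride elimination should give the C2=C3 enone regiospecifically, the trione being silylated on oxygen only until work-up.

Step 11
Reactants: 15 2-en-1-one
Product: 16 3α-isopropenyl 1-ketone
Conditions: CH2=C(CH3)MgBr (excess), CuBr·SMe2 (20 mol %), THF, −40 °C; then NH4Cl (aq)
Reagents that add atoms: isopropenylmagnesium bromide, CC(=C)[Mg]Br
Why: Copper-catalysed conjugate addition of a Grignard reagent: the β-face of the cyclopentenone is covered by the C4 methylene on the neighbouring C3a and by the angular methyl, so isopropenyl should enter C3 from the α-face, trans to C4, while the excess reagent first deprotonates the trione, whose enolate does not react.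

Step 12
Reactants: 16 3α-isopropenyl 1-ketone
Product: 17 CNP0510355.1 (target)
Conditions: NaBH4, MeOH, 0 °C
Reagents that add atoms: none
Why: Hydride reduction of a cyclopentanone flanked by a quaternary carbon: NaBH4 should approach anti to the angular methyl (α-face) and give the 1β-alcohol cis to that methyl, as in the reduction of 17-oxo steroids, while the trione survives as its unreactive enolate.

Compound list
1 | 2-allyl-2-methylcyclopentane-1,3-dione | C=CCC1(C)C(=O)CCC1=O | starting material
2 | (2S,3S)-2-allyl-3-hydroxy-2-methylcyclopentan-1-one (OH cis to allyl) | C=CC[C@]1(C)C(=O)CC[C@@H]1O | intermediate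
3 | (2S,3S)-2-allyl-2-methyl-3-(triethylsilyloxy)cyclopentan-1-one | C=CC[C@]1(C)C(=O)CC[C@@H]1O[Si](CC)(CC)CC | intermediate
4 | (1S,2R)-2-allyl-2-methyl-3-methylidenecyclopentyl triethylsilyl ether (allyl and silyloxy cis) | C=CC[C@]1(C)C(=C)CC[C@@H]1O[Si](CC)(CC)CC | intermediate
5 | thexylborepane: the trans-fused bicycle of 6 with B-(2,3-dimethylbutan-2-yl) in place of C5 | C1C[C@H](O[Si](CC)(CC)CC)[C@]2(C)CCCB(C(C)(C)C(C)C)C[C@@H]12 | intermediate
6 | 8a-methyl-1-(triethylsilyloxy)octahydroazulen-5(1H)-one, trans-fused (3a-H α, 8a-CH3 β, 1-OSiEt3 α) | C1C[C@H](O[Si](CC)(CC)CC)[C@]2(C)CCCC(=O)C[C@@H]12 | intermediate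
7 | 6-[(dimethylamino)methyl] derivative of 6 (Mannich base, both C6 epimers) | C1C[C@H](O[Si](CC)(CC)CC)[C@]2(C)CCC(CN(C)C)C(=O)C[C@@H]12 | intermediate
8 | 2-isobutyrylphloroglucinol, 1-(2,4,6-trihydroxyphenyl)-2-methylpropan-1-one | CC(C)C(=O)c1c(O)cc(O)cc1O | starting material
9 | norflavesone, 2-isobutyryl-4,4-dimethylcyclohexane-1,3,5-trione (enol form) | CC(C)C(=O)C1=C(O)CC(=O)C(C)(C)C1=O | intermediate
10 | tetracyclic hemiketal: rings A–D with 5-OH (both C5 epimers), H-6 α, 1α-OSiEt3, 3a-H α, 8a-CH3 β | C1C[C@H](O[Si](CC)(CC)CC)[C@]2(C)CC[C@H]3CC4=C(OC3(O)C[C@@H]12)C(C)(C)C(=O)C(C(=O)C(C)C)=C4O | intermediate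
11 | ring-opened tertiary carbinol: 5-hydroxy-5-methyl (both C5 epimers), trione joined through C9 to C6 | C1C[C@H](O[Si](CC)(CC)CC)[C@]2(C)CC[C@@H](CC3=C(O)C(C)(C)C(=O)C(C(=O)C(C)C)=C3O)C(C)(O)C[C@@H]12 | intermediate
12 | tetracyclic pyran lacking the isopropenyl group: 1α-OH, 5β-CH3, H-6 α, 3a-H α, 8a-CH3 β | C1C[C@H](O)[C@]2(C)CC[C@H]3CC4=C(O[C@]3(C)C[C@@H]12)C(C)(C)C(=O)C(C(=O)C(C)C)=C4O | intermediate
13 | 1-ketone of 12 | C1CC(=O)[C@]2(C)CC[C@H]3CC4=C(O[C@]3(C)C[C@@H]12)C(C)(C)C(=O)C(C(=O)C(C)C)=C4O | intermediate
14 | 1-(trimethylsilyloxy)-1-ene of 13 with the trione enol O-silylated | C1C=C(O[Si](C)(C)C)[C@]2(C)CC[C@H]3CC4=C(O[C@]3(C)C[C@@H]12)C(C)(C)C(=O)C(C(=O)C(C)C)=C4O[Si](C)(C)C | intermediate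
15 | 2-en-1-one | C1=CC(=O)[C@]2(C)CC[C@H]3CC4=C(O[C@]3(C)C[C@@H]12)C(C)(C)C(=O)C(C(=O)C(C)C)=C4O | intermediate
16 | 3α-isopropenyl 1-ketone | C=C(C)[C@@H]1CC(=O)[C@]2(C)CC[C@H]3CC4=C(O[C@]3(C)C[C@@H]12)C(C)(C)C(=O)C(C(=O)C(C)C)=C4O | intermediate
17 | CNP0510355.1: 1β-OH, 3α-isopropenyl, 3a-H α, 5β-CH3, H-6 α, 8a-CH3 β | C=C(C)[C@@H]1C[C@@H](O)[C@]2(C)CC[C@H]3CC4=C(O[C@]3(C)C[C@@H]12)C(C)(C)C(=O)C(C(=O)C(C)C)=C4O | target

Total step count: 12. Longest linear sequence: 11 steps (1 to 17 through steps 1–5 and 7–12).

Steps most likely to fail

Step 4. The second, ring-closing boron-to-carbon shift may stall on the crowded thexyl-capped borane, so that ring-opened carbinols form instead of the cycloheptanone. The fallback sets out from 4 and uses the tethered hydroboration only to deliver hydrogen: ThxBH2, then NaOH/H2O2, should give the trans diol F1. I2, PPh3 and imidazole would convert it into the diiodide F2. Double alkylation of TsCH2NC (NaH, DMSO/Et2O, high dilution) would close ring B at C5 as the cyclic α-tosyl isocyanide F3. Brief contact with dilute HCl in Et2O at 0 °C would hydrolyse it to 6, where the route is rejoined. Ring closure is then two C-alkylations of a carbonyl dianion equivalent, not a pair of shifts on boron.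

Step 5. Deprotonation at C4 may compete with deprotonation at C6, so regiocontrol in the kinetic enolisation is lost. The fallback sets out from 6 and puts the one-carbon unit in under thermodynamic control: reversible Claisen formylation (HCO2Et, NaH, THF) should settle on the less hindered C6 and give the hydroxymethylene ketone F4. Condensation of its formyl group with 9 and in situ transfer hydrogenation (L-proline, Hantzsch ester, CH2Cl2) would then give 10, where the route is rejoined.

Step 8. The C5 cation may lose a proton to ring alkenes and re-close at C6 to a spiro-dihydrofuran, or close with poor facial selectivity to the cis-fused pyran. The fallback sets out from 10 and swaps the roles of the partners: HC(OMe)3 and pyridinium p-toluenesulfonate in MeOH should give the methyl ketal F5 with loss of the silyl group. AlMe3 (CH2Cl2, −78 to 0 °C) would then ionise the exocyclic methoxy group and deliver methyl axially to the cyclic oxocarbenium ion, anti to the axial H-6, to give 12, where the route is rejoined.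

Further compounds
F1 | step 4 | trans diol: (1S)-1-triethylsilyloxy-2-methyl-2-(3-hydroxypropyl)-3-(hydroxymethyl)cyclopentane, CH2OH trans to the propyl chain | C1C[C@H](O[Si](CC)(CC)CC)[C@](C)(CCCO)[C@H]1CO
F2 | step 4 | the corresponding diiodide | C1C[C@H](O[Si](CC)(CC)CC)[C@](C)(CCCI)[C@H]1CI
F3 | step 4 | 5-isocyano-5-tosyl analogue of 6 (cyclic α-tosyl isocyanide) | C1C[C@H](O[Si](CC)(CC)CC)[C@]2(C)CCCC([N+]#[C-])(S(=O)(=O)c3ccc(C)cc3)C[C@@H]12
F4 | step 5 | 6-(hydroxymethylene) derivative of 6 | C1C[C@H](O[Si](CC)(CC)CC)[C@]2(C)CCC(=CO)C(=O)C[C@@H]12
F5 | step 8 | methyl ketal of desilylated 10 (5-OMe, both C5 epimers) | C1C[C@H](O)[C@]2(C)CC[C@H]3CC4=C(OC3(OC)C[C@@H]12)C(C)(C)C(=O)C(C(=O)C(C)C)=C4O
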